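All runs were generated by integration with made-up constants, and the scatter is random.

Slowness sits at the end of this chemistry, so I ask what a slow feed does to a last step that is already slow.

| flask | starting material | activator | remark | time |
|---|---|---|---|---|
| eta | 0.066 M | 2 equiv | run made earlier |  |
| beta | 0.092 M | 2 equiv | run made earlier |  |
| epsilon | 0.15 M | 2 equiv | run made earlier |  |
| dusk | 0.066 M (fed, over 8.0 min) | 2.00 equiv | all else is in the flask from the start; the feed brings no volume worth counting | 10 min |
| summer | 0.066 M | 2.00 equiv (in portions, 3, over 8.0 min) | first portion at the start, last at 8.0 min | 10 min |
| noon | 0.066 M | 2.00 equiv (fed, over 8.0 min) | all else is in the flask from the start; the feed brings no volume worth counting | 10 min |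
| midnight | 0.066 M | 2.00 equiv | everything together at the start | 10 min |

| run | time / min | ring / % |
|---|---|---|
| eta | 2.50 | 21.6 |
| eta | 5.00 | 32.9 |
| eta | 8.00 | 40.3 |
| eta | 10.0 | 41.0 |
| beta | 2.00 | 16.5 |
| beta | 4.00 | 30.3 |
| beta | 6.00 | 36.2 |
| beta | 8.00 | 40.8 |
| epsilon | 0.667 | 6.0 |
| epsilon | 1.33 | 14.1 |
| epsilon | 3.00 | 25.1 |
| epsilon | 8.00 | 42.8 |

(readings scatter by 1 percentage point)

1. the flask that comes out highest in amount of ring, in percent of the starting material charged, or "all alike" when all lie within 1.5 percentage points (dusk / summer / noon / midnight / all alike)
2. ring at the end, in percent of the starting material charged, dusk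
3. ring at the end, in percent of the starting material charged, summer
4. ring at the end, in percent of the starting material charged, noon
5. ring at the end, in percent of the starting material charged, midnight

- a species is counted by the starting material in it: one open dimer or idle adduct counts as two
- amounts and yields of ring count idle adduct too
- on the list of suspects stand: starting material + activator -> activated form; activated form -> ring; starting material + activated form -> open dimer; activated form -> side product; starting material + ring <-> idle adduct; activator -> decomposed reagent
- in an amount of ring, one idle adduct counts as one ring

At 8.00 min the eta, beta and epsilon runs read 40.3%, 40.8% and 42.8% of ring, although the starting c(starting material) is larger in epsilon than in eta by a factor 2.27. So I take c(activated form) as the concentration that sets the order: in these runs its first-order decay looks like the rate-limiting step. Eta's readings give a rate constant k of 0.259 min⁻¹, beta's give 0.265 min⁻¹, and eta puts the plateau at 45.3%.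

For dusk I fold k, 8.0 min and 10 min into one number, 0.749: the finished share, the part of an activated form made evenly over the feed that has decayed by the reading. Midnight's share is 0.925. Times the plateau, my dusk is 33.9% and my midnight 41.9%. In noon, activation should end at 4.00 min, when one equivalent has gone in, giving noon 39.3%. In summer, the first portion, 0.667 of activator, should activate as many equivalents of the starting material at the start, and the second portion the rest at 4.00 min, giving summer 39.8%. Midnight is my highest. As a test, the curve gives 41.9% for eta's last reading of 41.0%. But the share speaks of timing; how much gets activated under a feed stays untested.

The forecast names midnight, with dusk 33.5%, summer 39.5%, noon 38.5% and midnight 42.5%: “Each flask then depends on when activated form appears”.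

The flasks give dusk 24.3%, summer 32.1%, noon 32.4% and midnight 42.1%, so midnight is highest.

    starting material + activator → activated form (k = 0.480 M⁻¹ s⁻¹)
    activated form → ring (k = 0.00240 s⁻¹)
    starting material + activated form → open dimer (k = 0.0280 M⁻¹ s⁻¹)
    activated form → side product (k = 0.00250 s⁻¹)
    starting material + ring ⇌ idle adduct, settled at all times (K = 520 M⁻¹)
    activator → decomposed reagent (k = 0.00370 s⁻¹)

Dusk falls short of my 33.9%, and at 10.0 min it holds 0.0876 M of decomposed reagent against midnight's 0.0634 M. The share can still be tried on its own, without my plateau, on dusk left until 40 min. There it is 1.00, so dusk's 24.3% should grow to 32.4%. That flask holds 30.9% of ring, with activated form at 0%, activator at 0% and 8.64% of the starting material unreacted.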